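## The problem

Skeleton numbering used throughout: C1 is the benzylic CH2, C2=C3 the trisubstituted alkene (methyl on C3), C4 a CH2, C5 the chain ketone, C6 a CH2, C7 and C11 the ring quaternary carbons joined by the ring methylenes C8–C10, C12 the ring-bound ketone and C13–C15 the prenyl group.

- The target is an aryl-terminated diketone built on a 1,2-dimethylcyclopentane. Its adjacent quaternary carbons C7 and C11 carry a 2-oxoalkyl arm (C6–C5) and an acyl group (C12) on the same face, and they are the only stereocentres (7R,11R).
- Neither centre bears hydrogen, so nothing can be epimerised or corrected later, and no third stereocentre exists to steer them. Relative and absolute configuration must be fixed when C7 is joined to C11, by a temporary stereocentre.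
- Joining two fully substituted carbons is the central steric problem.
- Both ketones are β,γ-unsaturated (C5 against C2=C3, C12 against C14=C15), C1 is benzylic and allylic, and C4 and C13 are doubly activated. Base or acid late in the route would draw the alkenes into conjugation, so the ketones should appear late and under neutral conditions.
- The C2=C3 alkene must be E. The phenol para to the methoxy group is easily oxidised and has to stay masked through every oxidation.
- The enabling feature is that C11 carries a carboxyl-level carbon (C12) and C7, cis to it, a two-carbon arm (C6–C5). With C6=C5 as an alkene this is a cis-2-alkenylcycloalkanecarboxylic acid, the retron of an ester-enolate Claisen rearrangement. Tying the C12 oxygen to C5 gives a nine-membered lactone (O, C5, C6, C7, C8, C9, C10, C11, C12) in which one carbinol centre at C5 can dictate both quaternary carbons.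

## Retrosynthesis

**36 ⇒ 35 ⇒ 34.** No carbon–carbon bond is cut. Both ketones are traced to the diol 34 and the phenol to its triisopropylsilyl ether 35. Making both β,γ-enones in one buffered oxidation means neither has to survive a carbanion. The alternative of carrying one ketone through the construction of the other would need a mask. The forward steps must oxidise without alkene migration and desilylate without free base.

**34 ⇒ 30 + 32.** The C12–C13 bond is cut, giving an aldehyde-level C12 and a prenyl nucleophile from chloride 32 that must react at its unsubstituted terminus. Cutting C13–C14 instead (alkenylation of a C12 acetyl group) would compete with the same chemistry at C4. Acylation at the acid level risks over-addition and allylic transposition. The C12 aldehyde is held as lactol 30 with the C5 hydroxyl, so no protecting group is spent. The forward reaction asks for lactol opening and α-selective prenyl transfer, which the allylbarium reagent 33 provides.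

**30 ⇒ 31 ⇒ 29 ⇒ 28.** These are redox adjustments. The C5 ketone of 28 cannot coexist with a prenyl carbanion. Reducing it (with the ester) to diol 29 turns the C5 oxygen into the internal protecting group of the C12 aldehyde, reached through lactone 31. Three redox steps are paid, and no protection or deprotection.

**28 ⇒ 17 + 26.** The C3–C4 bond is cut between the enolate of methyl ketone 17 and alkenyl iodide 26.
- This splits the molecule into halves of similar size and brings the E alkene in ready-made.
- Cutting C4–C5 would need a C5 aldehyde that the route does not supply, and an allyl nucleophile that tends to react with transposition.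
- Alkenylation is placed before prenylation because a C12 prenyl ketone, with its acidic C13, would compete for base and palladium.
- The C12 carbon is carried as a tert-butyl ester, which has no α-hydrogen and resists attack by the enolate.
- The forward step must enolise the methyl group and not the neopentyl C6, and must protonate the product dienolate at the α-carbon.

**26 ⇒ 24 ⇒ 23 ⇒ 21 + 22; 21 ⇒ 19 ⇒ 18.** The C–I bond comes from hydrozirconation–iodination of alkyne 24. The benzylic C–O bond of 23 is removed by ionic hydrogenation. C1–C2 comes from propynyl Grignard 22 and aldehyde 21. The aryl–C1 bond comes from methoxy-directed lithiation of silyl ether 19, made from phenol 18. Each step is standard, and the arene oxygenation pattern is bought with 18.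

**17 ⇒ 16 ⇒ 14 ⇒ 13.** The C5 oxygen is introduced by hydroboration of the propenyl group, with boron going to C5, remote from quaternary C7, followed by oxidation. The acid 13 is first capped as tert-butyl ester 14. Hydroboration must precede the arrival of any other alkene, since a borane would not tell the propenyl group from a prenyl or aryl-allyl group.

**13 ⇒ 10.** This is the key cut: C7–C11 is broken and O–C5 reconnected, giving the nine-membered lactone 10. Two quaternary carbons, their cis relationship, their absolute configuration and the carbocycle are all traded for one carbinol centre and a Z alkene. The forward step asks for an endocyclic silyl ketene acetal and a [3,3] shift through the only accessible (boat) array.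

**10 ⇒ 8 ⇒ 7 ⇒ 4 + 5.** The lactone C–O bond is cut (macrolactonisation of seco acid 8). The C7–C8 bond is then cut by B-alkyl Suzuki coupling of the (Z)-iodo allylic alcohol 4 with the borane 6 from commercial ester 5. A terpene-alcohol route to the same seco acid would need allylic oxidation, conjugate reduction, a configurationally fragile Z-enal and an asymmetric methyl addition. The coupling reaches 7 in one step with the alkene geometry already fixed.

**4 ⇒ 2 ⇒ 1.** Hydroxyl-directed trans-hydroalumination–iodination of alkynol 2 sets the Z geometry. Asymmetric transfer hydrogenation of ynone 1 sets the single controlling stereocentre catalytically.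

## Roads not taken

**Alternative 1: photocycloaddition of a chiral dioxinone to 1,2-dimethylcyclopentene.**
- Cut: C6–C7 and C11–C12 together. The ring and both methyl groups come from the symmetrical alkene A2.
- Forward key step: irradiation of dioxinone A1 (the enantiomer that delivers the required C7 and C11 configurations) with A2 gives the cyclobutane photoadduct A3. Later retro-aldol opening releases C12 as an acetyl group and C5 as a carboxyl.
- Merits: both quaternary carbons form in one step from a trivial alkene, the cis relationship is guaranteed by the ring fusion, and the two arms emerge differentiated. The core is reached in fewer steps than in the chosen plan, with no medium-ring lactonisation.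
- Weak points: a tetrasubstituted alkene is a poor partner for enone photocycloaddition. Because A2 is symmetrical, the enantiomeric purity of the core equals the facial selectivity at A1, which rests on a remote acetal centre. After fragmentation, C13 must be alkenylated and the C5 carboxyl turned into a ketone with an allylic C4 nucleophile, so the chemoselectivity problems of the end game return.
- Comparison: this road is shorter to the core. Against that, the chosen plan relays configuration through a ring-constrained sigmatropic array whose sense is fixed by allylic strain, uses only ground-state chemistry, and delivers C5 as an alkene that is oxygenated regioselectively.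

**Alternative 2: enzymatic Baeyer–Villiger desymmetrisation.**
- Cut: the C5–C12 bond of a temporary cyclopentanone in the meso ketone A4.
- Forward key step: a monooxygenase inserts oxygen on one enantiotopic side only, giving lactone A5 with C5 as the acyl arm and C12 as the oxygenated arm.
- Merits: the absolute configuration comes from a catalytic, reagent-controlled step on a meso compound. The two arms appear at different and useful oxidation levels without any protecting group. In this respect the road is better than the chosen plan, where acid 13 still needs hydroboration and three redox steps.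
- Weak points: A4 already contains both quaternary carbons, so the hardest bond is moved to an unsolved earlier stage. Enzyme acceptance and the sense of oxygen insertion next to two neopentyl-type α-carbons would need a screen. Opening A5 at C5 with a C4 nucleophile again raises over-addition and allylic transposition.
- Comparison: the chosen plan sets against it one predictable step that forges the quaternary pair, its cis relation and its absolute configuration, from a lactone (10) made in five steps from catalogue chemicals.

**Alternative 3: conjugate addition and enolate prenylation on a bicyclic enone.**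
- Cut: C11–CH3 and C12–C13.
- Forward key step: a methyl cuprate adds to C11 of enone A6 and the resulting enolate is alkylated at C12 by a prenyl halide, giving ketone A7. The temporary ring is opened oxidatively later.
- Merits: the prenyl group enters by simple C-alkylation in the same flask, which is more direct than the barium reagent and lactol detour of the chosen route. The cis fusion is enforced by the bicycle and the enolate is regiodefined.
- Weak points: cuprate addition to a β,β-disubstituted enone whose β-carbon adjoins an existing quaternary carbon is among the least reactive cases. The absolute configuration must already reside in A6, which needs its own asymmetric synthesis of a quaternary centre. Oxidative opening of the C5–C12 bond has to be done beside a prenyl alkene that peracids epoxidise.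
- Comparison: this road is better for the prenyl group alone. The chosen plan answers with one stereocontrolling step for both quaternary carbons and with oxidations that never meet an unprotected electron-rich alkene under electrophilic conditions.

Key step: step 6

Remark: carbinol centres that are later oxidised to ketones (C5 in 16, 29, 30, 31, 34; C12 in 30 and 34) and the α-carbon of 5–10 are carried as epimer mixtures and written without a descriptor; 1, 5, 18, 22 and 32 are taken as catalogue chemicals.

## Steps

Step 1
Reactants: 1 pent-3-yn-2-one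
Product: 2 (2R)-pent-3-yn-2-ol
Conditions: Ru[(R,R)-TsNCH(Ph)CH(Ph)NH](p-cymene) (0.5 mol%), i-PrOH, rt
Reagents that add atoms: none
Why: Noyori asymmetric transfer hydrogenation of an alkynyl ketone; the alkynyl group takes the place of the aryl group of an aryl ketone in the six-membered hydride-transfer transition state, so the (R,R)-ligand should give the (R)-carbinol, and the triple bond is not reduced.

Step 2
Reactants: 2 (2R)-pent-3-yn-2-ol
Product: 4 (2R,3Z)-4-iodopent-3-en-2-ol, via cyclic alkenylaluminate 3 (not isolated)
Conditions: NaAlH2(OCH2CH2OMe)2, THF, 0 °C to rt; then I2, −78 to 0 °C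
Reagents that add atoms: iodine, II
Why: Hydroxyl-directed trans-hydroalumination of a propargylic alcohol places aluminium on the distal alkyne carbon cis to the carbinol, and iodinolysis with retention gives the Z iodide; the carbinol centre is not touched.

Step 3
Reactants: 5 ethyl 2-methylpent-4-enoate, 4 (2R,3Z)-4-iodopent-3-en-2-ol
Product: 7 ethyl (6Z,8R)-8-hydroxy-2,6-dimethylnon-6-enoate, via B-alkyl-9-BBN 6 (not isolated)
Conditions: 5, 9-BBN, THF, rt; then 4, PdCl2(dppf) (5 mol%), AsPh3, Cs2CO3, DMF/H2O, rt
Reagents that add atoms: none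
Why: Anti-Markovnikov hydroboration followed by B-alkyl Suzuki–Miyaura coupling; the alkenyl carbon reacts with retention, so the chain enters cis to the carbinol and the Z trisubstituted alkene is fixed, and the free hydroxyl and the ester are tolerated.

Step 4
Reactants: 7 ethyl (6Z,8R)-8-hydroxy-2,6-dimethylnon-6-enoate
Product: 8 (6Z,8R)-8-hydroxy-2,6-dimethylnon-6-enoic acid
Conditions: LiOH, THF/MeOH/H2O, rt; then 1 M HCl to pH 3, 0 °C
Reagents that add atoms: lithium hydroxide, [Li+].[OH-]
Why: Ester saponification; cold, brief acidification avoids ionisation of the allylic alcohol.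

Step 5
Reactants: 8 (6Z,8R)-8-hydroxy-2,6-dimethylnon-6-enoic acid
Product: 10 (7Z,9R)-3,7,9-trimethyl-4,5,6,9-tetrahydro-3H-oxonin-2-one, via mixed anhydride 9 (not isolated)
Conditions: 2,4,6-trichlorobenzoyl chloride, Et3N, THF, rt; then slow addition to DMAP, toluene, 110 °C (high dilution)
Reagents that add atoms: none
Why: Yamaguchi macrolactonisation; the Z alkene brings the chain ends together, which is what makes nine-membered Z-alkenyl lactones accessible, and acyl–oxygen bond formation leaves the C5 configuration intact.

Step 6
Reactants: 10 (7Z,9R)-3,7,9-trimethyl-4,5,6,9-tetrahydro-3H-oxonin-2-one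
Product: 13 (1R,2R)-1,2-dimethyl-2-[(E)-prop-1-enyl]cyclopentane-1-carboxylic acid, via silyl ketene acetal 11 (not isolated), via silyl ester 12 (not isolated)
Conditions: LiN(i-Pr)2, THF, −78 °C; TBSCl, HMPA, −78 °C to rt; toluene, 110 °C; then 1 M HCl, THF, rt
Reagents that add atoms: none
Why: Ireland–Claisen rearrangement in its ring-contracting form, the known behaviour of medium-ring lactone silyl ketene acetals. LiN(i-Pr)2 removes the C11 hydrogen of either epimer and O-silylation gives the endocyclic, tetrasubstituted ketene acetal 11, whose geometry is fixed by the ring. On heating, the O–C5 bond breaks and the C7–C11 bond forms in a concerted suprafacial [3,3] shift; because C7 and C11 are tied by the bridge C8–C10, only a boat-shaped six-atom array is within reach. The cyclopentane thus closes by transannular C–C bond formation inside the nine-membered ring (a 9 to 5 contraction) and not by a polar cyclisation. C12 and C6 stay linked through O–C5 until the new bond exists, so they must emerge cis, which sets the relative configuration of C7 and C11. The absolute configuration comes from C5: its methyl group takes the outward position to avoid A(1,3) strain with C8 across the Z alkene, the ketene acetal adds to the alkene face from which oxygen departs, and (R)-C5 is relayed to (7R,11R) with an E propenyl group. The step needs O- and not C-silylation and a rearrangement faster than ketene acetal decomposition; the hindered enolate with TBSCl/HMPA secures the first and the pre-organised ring the second. Acidic work-up hydrolyses silyl ester 12 to acid 13.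

Step 7
Reactants: 13 (1R,2R)-1,2-dimethyl-2-[(E)-prop-1-enyl]cyclopentane-1-carboxylic acid
Product: 14 tert-butyl (1R,2R)-1,2-dimethyl-2-[(E)-prop-1-enyl]cyclopentane-1-carboxylate
Conditions: Me2NCH(O-t-Bu)2, toluene, 80 °C
Reagents that add atoms: N,N-dimethylformamide di-tert-butyl acetal, CN(C)C(OC(C)(C)C)OC(C)(C)C
Why: Esterification by O-alkylation of the carboxylate with a tert-butyl cation equivalent, so the hindrance at the acyl carbon does not matter; the tert-butyl ester is chosen because it later resists attack by the C4 enolate.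

Step 8
Reactants: 14 tert-butyl (1R,2R)-1,2-dimethyl-2-[(E)-prop-1-enyl]cyclopentane-1-carboxylate
Product: 16 tert-butyl (1R,2R)-2-(2-hydroxypropyl)-1,2-dimethylcyclopentane-1-carboxylate, via B-alkyl-9-BBN 15 (not isolated)
Conditions: 9-BBN, THF, 65 °C; then NaOH, H2O2, 0 °C to rt
Reagents that add atoms: hydrogen peroxide, OO
Why: Hydroboration–oxidation; 9-BBN places boron on C5, the alkene carbon remote from quaternary C7, and oxidation with retention gives the secondary alcohol, whose configuration is of no consequence.

Step 9
Reactants: 16 tert-butyl (1R,2R)-2-(2-hydroxypropyl)-1,2-dimethylcyclopentane-1-carboxylate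
Product: 17 tert-butyl (1R,2R)-1,2-dimethyl-2-(2-oxopropyl)cyclopentane-1-carboxylate
Conditions: Dess–Martin periodinane, NaHCO3, CH2Cl2, rt
Reagents that add atoms: none
Why: Dess–Martin oxidation of a secondary alcohol to the methyl ketone under neutral conditions; no epimerisable centre is present.

Step 10
Reactants: 18 4-methoxy-3-methylphenol
Product: 19 triisopropyl(4-methoxy-3-methylphenoxy)silane
Conditions: TIPSCl, imidazole, DMF, rt
Reagents that add atoms: chlorotriisopropylsilane, CC(C)[Si](Cl)(C(C)C)C(C)C
Why: Silylation of the phenol; the bulky silyl ether survives organolithium, acid and hydride reagents, is a poor ortho-director and leaves with fluoride at the end.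

Step 11
Reactants: 19 triisopropyl(4-methoxy-3-methylphenoxy)silane
Product: 21 2-methoxy-3-methyl-5-(triisopropylsilyloxy)benzaldehyde, via aryllithium 20 (not isolated)
Conditions: n-BuLi, TMEDA, Et2O, 0 °C to rt; then DMF, −78 °C to rt; aq. NH4Cl
Reagents that add atoms: N,N-dimethylformamide, CN(C)C=O
Why: Directed ortho-metalation; the methoxy group directs lithiation to its only free ortho position (the other bears the methyl group) while the bulky silyl ether shields its own flanks, and DMF formylates the aryllithium.

Step 12
Reactants: 21 2-methoxy-3-methyl-5-(triisopropylsilyloxy)benzaldehyde, 22 prop-1-ynylmagnesium bromide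
Product: 23 1-[2-methoxy-3-methyl-5-(triisopropylsilyloxy)phenyl]but-2-yn-1-ol
Conditions: THF, 0 °C; aq. NH4Cl
Reagents that add atoms: none
Why: Grignard addition of an alkynyl nucleophile to an aryl aldehyde; the new carbinol centre is removed in the next step.

Step 13
Reactants: 23 1-[2-methoxy-3-methyl-5-(triisopropylsilyloxy)phenyl]but-2-yn-1-ol
Product: 24 [3-(but-2-ynyl)-4-methoxy-5-methylphenoxy]triisopropylsilane
Conditions: Et3SiH, CF3CO2H, CH2Cl2, 0 °C
Reagents that add atoms: none
Why: Ionic hydrogenation; the benzylic, propargylic cation stabilised by the ortho-methoxyaryl group is captured by the silane, and the aryl silyl ether tolerates brief cold acid.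

Step 14
Reactants: 24 [3-(but-2-ynyl)-4-methoxy-5-methylphenoxy]triisopropylsilane
Product: 26 {3-[(2E)-3-iodobut-2-enyl]-4-methoxy-5-methylphenoxy}triisopropylsilane, via alkenylzirconocene chloride 25 (not isolated)
Conditions: Cp2Zr(H)Cl (1.5 equiv), THF, 50 °C; then I2, 0 °C
Reagents that add atoms: iodine, II
Why: Hydrozirconation–iodination; syn addition of Zr–H and equilibration with excess hydride move zirconium to the less hindered, methyl-bearing alkyne carbon, and iodinolysis with retention gives the E iodide with iodine trans to the benzylic CH2.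

Step 15
Reactants: 17 tert-butyl (1R,2R)-1,2-dimethyl-2-(2-oxopropyl)cyclopentane-1-carboxylate, 26 {3-[(2E)-3-iodobut-2-enyl]-4-methoxy-5-methylphenoxy}triisopropylsilane
Product: 28 tert-butyl (1R,2R)-2-{(4E)-6-[2-methoxy-3-methyl-5-(triisopropylsilyloxy)phenyl]-4-methyl-2-oxohex-4-enyl}-1,2-dimethylcyclopentane-1-carboxylate, via lithium enolate 27 (not isolated)
Conditions: LiN(SiMe3)2 (2.2 equiv), Pd2(dba)3 (2.5 mol%), P(t-Bu)3 (6 mol%), toluene, rt; then AcOH, −78 °C
Reagents that add atoms: none
Why: Palladium-catalysed α-alkenylation of a ketone enolate; the methyl terminus C4 is enolised and coupled because C6 is neopentyl, and oxidative addition of 26 to zerovalent palladium and reductive elimination keep the E geometry. The second equivalent of base holds the product as its dienolate, and cold protonation at the α-carbon returns the β,γ-unsaturated ketone; the tert-butyl ester is inert.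

Step 16
Reactants: 28 tert-butyl (1R,2R)-2-{(4E)-6-[2-methoxy-3-methyl-5-(triisopropylsilyloxy)phenyl]-4-methyl-2-oxohex-4-enyl}-1,2-dimethylcyclopentane-1-carboxylate
Product: 29 (4E)-1-[(1R,2R)-2-(hydroxymethyl)-1,2-dimethylcyclopentyl]-6-[2-methoxy-3-methyl-5-(triisopropylsilyloxy)phenyl]-4-methylhex-4-en-2-ol
Conditions: i-Bu2AlH (5 equiv), CH2Cl2, −78 °C to rt; aq. potassium sodium tartrate
Reagents that add atoms: none
Why: Hydride reduction of ketone and ester to the diol; it takes the base-sensitive enone out of play while C12 is elaborated, and the aryl silyl ether and both alkenes are inert to the aluminium hydride.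

Step 17
Reactants: 29 (4E)-1-[(1R,2R)-2-(hydroxymethyl)-1,2-dimethylcyclopentyl]-6-[2-methoxy-3-methyl-5-(triisopropylsilyloxy)phenyl]-4-methylhex-4-en-2-ol
Product: 31 (4aR,7aR)-3-{(2E)-4-[2-methoxy-3-methyl-5-(triisopropylsilyloxy)phenyl]-2-methylbut-2-enyl}-4a,7a-dimethylhexahydrocyclopenta[c]pyran-1(3H)-one, via lactol 30 (not isolated)
Conditions: TEMPO (20 mol%), PhI(OAc)2 (2.5 equiv), CH2Cl2, rt
Reagents that add atoms: none
Why: Nitroxyl-catalysed oxidation selective for the primary alcohol; the hydroxy aldehyde closes onto the C5 hydroxyl and the lactol is oxidised on to the δ-lactone, so C5 is protected internally.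

Step 18
Reactants: 31 (4aR,7aR)-3-{(2E)-4-[2-methoxy-3-methyl-5-(triisopropylsilyloxy)phenyl]-2-methylbut-2-enyl}-4a,7a-dimethylhexahydrocyclopenta[c]pyran-1(3H)-one
Product: 30 (4aR,7aR)-3-{(2E)-4-[2-methoxy-3-methyl-5-(triisopropylsilyloxy)phenyl]-2-methylbut-2-enyl}-4a,7a-dimethyloctahydrocyclopenta[c]pyran-1-ol
Conditions: i-Bu2AlH (1.2 equiv), CH2Cl2, −78 °C; aq. potassium sodium tartrate
Reagents that add atoms: none
Why: Partial reduction of a lactone to the lactol; the tetrahedral aluminate is stable at low temperature, so reduction stops at the aldehyde level.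

Step 19
Reactants: 30 (4aR,7aR)-3-{(2E)-4-[2-methoxy-3-methyl-5-(triisopropylsilyloxy)phenyl]-2-methylbut-2-enyl}-4a,7a-dimethyloctahydrocyclopenta[c]pyran-1-ol, 32 1-chloro-3-methylbut-2-ene
Product: 34 (4E)-1-[(1R,2R)-2-(1-hydroxy-4-methylpent-3-enyl)-1,2-dimethylcyclopentyl]-6-[2-methoxy-3-methyl-5-(triisopropylsilyloxy)phenyl]-4-methylhex-4-en-2-ol, via prenylbarium chloride 33 (not isolated)
Conditions: Li, biphenyl, BaI2, THF, rt; 32, −78 °C; then 30 (0.33 equiv), −78 to −40 °C; aq. NH4Cl
Reagents that add atoms: none
Why: Allylbarium addition to an aldehyde presented as its lactol; the first equivalent forms the lactolate, which opens to the alkoxy aldehyde, and the barium reagent attacks through its unsubstituted α-carbon to give the linear prenyl carbinol. No ketone or ester is present, and both carbinol configurations are irrelevant.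

Step 20
Reactants: 34 (4E)-1-[(1R,2R)-2-(1-hydroxy-4-methylpent-3-enyl)-1,2-dimethylcyclopentyl]-6-[2-methoxy-3-methyl-5-(triisopropylsilyloxy)phenyl]-4-methylhex-4-en-2-ol
Product: 35 (4E)-1-[(1R,2R)-1,2-dimethyl-2-(4-methylpent-3-enoyl)cyclopentyl]-6-[2-methoxy-3-methyl-5-(triisopropylsilyloxy)phenyl]-4-methylhex-4-en-2-one
Conditions: Dess–Martin periodinane (3 equiv), NaHCO3, CH2Cl2, 0 °C to rt
Reagents that add atoms: none
Why: Double Dess–Martin oxidation of two homoallylic alcohols to β,γ-unsaturated ketones under buffered, non-basic conditions, so neither alkene should migrate; the phenol is still silylated and safe from the oxidant.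

Step 21
Reactants: 35 (4E)-1-[(1R,2R)-1,2-dimethyl-2-(4-methylpent-3-enoyl)cyclopentyl]-6-[2-methoxy-3-methyl-5-(triisopropylsilyloxy)phenyl]-4-methylhex-4-en-2-one
Product: 36 (4E)-6-(5-hydroxy-2-methoxy-3-methylphenyl)-1-[(1R,2R)-1,2-dimethyl-2-(4-methylpent-3-enoyl)cyclopentyl]-4-methylhex-4-en-2-one
Conditions: Bu4NF, AcOH, THF, 0 °C
Reagents that add atoms: none
Why: Fluoride cleavage of an aryl silyl ether, buffered with acetic acid so that neither fluoride nor phenoxide acts as a base on the two skipped enones.

## Compound list

1 | pent-3-yn-2-one | CC#CC(C)=O | starting material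
2 | (2R)-pent-3-yn-2-ol | C[C@@H](O)C#CC | intermediate
3 | sodium cyclic alkenylaluminate from 2 (five-membered 1,2-oxaaluminate, two 2-methoxyethoxy groups on aluminium) | [Na+].C[C@H]1O[Al-](OCCOC)(OCCOC)C(C)=C1 | intermediate
4 | (2R,3Z)-4-iodopent-3-en-2-ol | C[C@@H](O)/C=C(\I)C | intermediate
5 | ethyl 2-methylpent-4-enoate (racemic) | CCOC(=O)C(C)CC=C | starting material
6 | ethyl 5-(9-borabicyclo[3.3.1]nonan-9-yl)-2-methylpentanoate | CCOC(=O)C(C)CCCB1C2CCCC1CCC2 | intermediate
7 | ethyl (6Z,8R)-8-hydroxy-2,6-dimethylnon-6-enoate (C2 epimers) | CCOC(=O)C(C)CCC/C(C)=C\[C@@H](C)O | intermediate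
8 | (6Z,8R)-8-hydroxy-2,6-dimethylnon-6-enoic acid (C2 epimers) | OC(=O)C(C)CCC/C(C)=C\[C@@H](C)O | intermediate
9 | (6Z,8R)-8-hydroxy-2,6-dimethylnon-6-enoic 2,4,6-trichlorobenzoic anhydride | Clc1cc(Cl)c(c(Cl)c1)C(=O)OC(=O)C(C)CCC/C(C)=C\[C@@H](C)O | intermediate
10 | (7Z,9R)-3,7,9-trimethyl-4,5,6,9-tetrahydro-3H-oxonin-2-one (C3 epimers) | C[C@@H]1/C=C(C)\CCCC(C)C(=O)O1 | intermediate
11 | tert-butyldimethylsilyl ketene acetal of 10 (endocyclic C3=C2, ring atoms C4 and O1 cis; 9R, 7Z) | C[C@@H]1/C=C(C)\CCC/C(C)=C(O[Si](C)(C)C(C)(C)C)\O1 | intermediate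
12 | tert-butyldimethylsilyl (1R,2R)-1,2-dimethyl-2-[(E)-prop-1-enyl]cyclopentane-1-carboxylate | C/C=C/[C@@]1(C)CCC[C@@]1(C)C(=O)O[Si](C)(C)C(C)(C)C | intermediate
13 | (1R,2R)-1,2-dimethyl-2-[(E)-prop-1-enyl]cyclopentane-1-carboxylic acid | C/C=C/[C@@]1(C)CCC[C@@]1(C)C(O)=O | intermediate
14 | tert-butyl (1R,2R)-1,2-dimethyl-2-[(E)-prop-1-enyl]cyclopentane-1-carboxylate | C/C=C/[C@@]1(C)CCC[C@@]1(C)C(=O)OC(C)(C)C | intermediate
15 | tert-butyl (1R,2R)-2-[2-(9-borabicyclo[3.3.1]nonan-9-yl)propyl]-1,2-dimethylcyclopentane-1-carboxylate | CC(C[C@@]1(C)CCC[C@@]1(C)C(=O)OC(C)(C)C)B1C2CCCC1CCC2 | intermediate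
16 | tert-butyl (1R,2R)-2-(2-hydroxypropyl)-1,2-dimethylcyclopentane-1-carboxylate (carbinol epimers) | CC(O)C[C@@]1(C)CCC[C@@]1(C)C(=O)OC(C)(C)C | intermediate
17 | tert-butyl (1R,2R)-1,2-dimethyl-2-(2-oxopropyl)cyclopentane-1-carboxylate | CC(=O)C[C@@]1(C)CCC[C@@]1(C)C(=O)OC(C)(C)C | intermediate
18 | 4-methoxy-3-methylphenol | COc1ccc(O)cc1C | starting material
19 | triisopropyl(4-methoxy-3-methylphenoxy)silane | COc1ccc(O[Si](C(C)C)(C(C)C)C(C)C)cc1C | intermediate
20 | [2-methoxy-3-methyl-5-(triisopropylsilyloxy)phenyl]lithium | [Li]c1cc(O[Si](C(C)C)(C(C)C)C(C)C)cc(C)c1OC | intermediate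
21 | 2-methoxy-3-methyl-5-(triisopropylsilyloxy)benzaldehyde | COc1c(C)cc(O[Si](C(C)C)(C(C)C)C(C)C)cc1C=O | intermediate
22 | prop-1-ynylmagnesium bromide | CC#C[Mg]Br | starting material
23 | 1-[2-methoxy-3-methyl-5-(triisopropylsilyloxy)phenyl]but-2-yn-1-ol (racemic) | COc1c(C)cc(O[Si](C(C)C)(C(C)C)C(C)C)cc1C(O)C#CC | intermediate
24 | [3-(but-2-ynyl)-4-methoxy-5-methylphenoxy]triisopropylsilane | COc1c(C)cc(O[Si](C(C)C)(C(C)C)C(C)C)cc1CC#CC | intermediate
25 | chlorobis(cyclopentadienyl){(2E)-4-[2-methoxy-3-methyl-5-(triisopropylsilyloxy)phenyl]but-2-en-2-yl}zirconium | COc1c(C)cc(O[Si](C(C)C)(C(C)C)C(C)C)cc1C/C=C(\C)[Zr](Cl)(C1C=CC=C1)C1C=CC=C1 | intermediate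
26 | {3-[(2E)-3-iodobut-2-enyl]-4-methoxy-5-methylphenoxy}triisopropylsilane | COc1c(C)cc(O[Si](C(C)C)(C(C)C)C(C)C)cc1C/C=C(\C)I | intermediate
27 | lithium enolate of 17 (terminal, C4=C5) | [Li]OC(=C)C[C@@]1(C)CCC[C@@]1(C)C(=O)OC(C)(C)C | intermediate
28 | tert-butyl (1R,2R)-2-{(4E)-6-[2-methoxy-3-methyl-5-(triisopropylsilyloxy)phenyl]-4-methyl-2-oxohex-4-enyl}-1,2-dimethylcyclopentane-1-carboxylate | COc1c(C)cc(O[Si](C(C)C)(C(C)C)C(C)C)cc1C/C=C(\C)CC(=O)C[C@@]1(C)CCC[C@@]1(C)C(=O)OC(C)(C)C | intermediate
29 | (4E)-1-[(1R,2R)-2-(hydroxymethyl)-1,2-dimethylcyclopentyl]-6-[2-methoxy-3-methyl-5-(triisopropylsilyloxy)phenyl]-4-methylhex-4-en-2-ol (carbinol epimers) | COc1c(C)cc(O[Si](C(C)C)(C(C)C)C(C)C)cc1C/C=C(\C)CC(O)C[C@@]1(C)CCC[C@@]1(C)CO | intermediate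
30 | (4aR,7aR)-3-{(2E)-4-[2-methoxy-3-methyl-5-(triisopropylsilyloxy)phenyl]-2-methylbut-2-enyl}-4a,7a-dimethyloctahydrocyclopenta[c]pyran-1-ol (epimers at C1 and C3) | COc1c(C)cc(O[Si](C(C)C)(C(C)C)C(C)C)cc1C/C=C(\C)CC1C[C@@]2(C)CCC[C@@]2(C)C(O)O1 | intermediate
31 | (4aR,7aR)-3-{(2E)-4-[2-methoxy-3-methyl-5-(triisopropylsilyloxy)phenyl]-2-methylbut-2-enyl}-4a,7a-dimethylhexahydrocyclopenta[c]pyran-1(3H)-one (C3 epimers) | COc1c(C)cc(O[Si](C(C)C)(C(C)C)C(C)C)cc1C/C=C(\C)CC1C[C@@]2(C)CCC[C@@]2(C)C(=O)O1 | intermediate
32 | 1-chloro-3-methylbut-2-ene | CC(C)=CCCl | starting material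
33 | (3-methylbut-2-enyl)barium chloride | CC(C)=CC[Ba]Cl | intermediate
34 | (4E)-1-[(1R,2R)-2-(1-hydroxy-4-methylpent-3-enyl)-1,2-dimethylcyclopentyl]-6-[2-methoxy-3-methyl-5-(triisopropylsilyloxy)phenyl]-4-methylhex-4-en-2-ol (carbinol epimers) | COc1c(C)cc(O[Si](C(C)C)(C(C)C)C(C)C)cc1C/C=C(\C)CC(O)C[C@@]1(C)CCC[C@@]1(C)C(O)CC=C(C)C | intermediate
35 | (4E)-1-[(1R,2R)-1,2-dimethyl-2-(4-methylpent-3-enoyl)cyclopentyl]-6-[2-methoxy-3-methyl-5-(triisopropylsilyloxy)phenyl]-4-methylhex-4-en-2-one | COc1c(C)cc(O[Si](C(C)C)(C(C)C)C(C)C)cc1C/C=C(\C)CC(=O)C[C@@]1(C)CCC[C@@]1(C)C(=O)CC=C(C)C | intermediate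
36 | (4E)-6-(5-hydroxy-2-methoxy-3-methylphenyl)-1-[(1R,2R)-1,2-dimethyl-2-(4-methylpent-3-enoyl)cyclopentyl]-4-methylhex-4-en-2-one | COc1c(C)cc(O)cc1C/C=C(\C)CC(=O)C[C@@]1(C)CCC[C@@]1(C)C(=O)CC=C(C)C | target

## Step count and least certain steps

Total: 21 steps. Longest linear sequence: 16 steps (steps 1–9, then 15–21, from pent-3-yn-2-one). The aryl branch (steps 10–14) joins at step 15.

**Step 6 (key step).**
- Risk: both ends of the new bond are fully substituted, so the rearrangement may be slow enough for thermal breakdown of the ketene acetal to compete. Leakage through the boat with the C5 methyl turned inward would erode the transfer of chirality.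
- Fallback: build the C11 methyl group after the ring contraction.
  - It sets out from iodide 4. Coupling with the 9-BBN adduct of ethyl pent-4-enoate (conditions of step 3) should give ethyl (6Z,8R)-8-hydroxy-6-methylnon-6-enoate F1.
  - Saponification gives (6Z,8R)-8-hydroxy-6-methylnon-6-enoic acid F2, and Yamaguchi lactonisation gives (7Z,9R)-7,9-dimethyl-4,5,6,9-tetrahydro-3H-oxonin-2-one F3.
  - F3 has an unsubstituted enolate carbon, the substrate type for which the ring contraction is established. It should give (1R,2R)-2-methyl-2-[(E)-prop-1-enyl]cyclopentane-1-carboxylic acid F4, which is esterified as in step 7 to tert-butyl (1R,2R)-2-methyl-2-[(E)-prop-1-enyl]cyclopentane-1-carboxylate F5.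
  - Enolisation of F5 with LiN(i-Pr)2 and C-methylation with MeI, expected trans to the larger propenyl group on C7, comes back to the route at 14. The facial preference is less secure than the ring-enforced one, and the epimer would have to be separated.

**Step 15.**
- Risk: slow coupling of the hindered trisubstituted iodide, leaving the enolate time for self-condensation, and protonation of the product dienolate at the γ-carbon, which moves the alkene into conjugation.
- Fallback: reverse the polarity and avoid base.
  - It sets out from 17. Kinetic silylation (LiN(i-Pr)2, TMSCl, −78 °C) gives tert-butyl (1R,2R)-1,2-dimethyl-2-[2-(trimethylsilyloxy)prop-2-enyl]cyclopentane-1-carboxylate F6.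
  - N-bromosuccinimide gives tert-butyl (1R,2R)-2-(3-bromo-2-oxopropyl)-1,2-dimethylcyclopentane-1-carboxylate F7.
  - Nickel-catalysed cross-coupling of this α-bromo ketone with alkenylzirconocene 25 (made from 24 as in step 14; NiCl2(glyme), 2,2′-bipyridine, THF) joins C3 to C4 under neutral conditions and comes back to the route at 28.

**Step 19.**
- Risk: the barium lactolate may fail to open to the aldehyde at the low temperature at which the reagent keeps its regioselectivity. The reaction would then stall or, on warming, transfer the prenyl group through its substituted terminus.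
- Fallback: an open-chain aldehyde and a non-ambident nucleophile.
  - It sets out from 28. NaBH4 gives tert-butyl (1R,2R)-2-{(4E)-2-hydroxy-6-[2-methoxy-3-methyl-5-(triisopropylsilyloxy)phenyl]-4-methylhex-4-enyl}-1,2-dimethylcyclopentane-1-carboxylate F8.
  - Triethylsilyl triflate and 2,6-lutidine give its triethylsilyl ether F9.
  - i-Bu2AlH gives [(1R,2R)-2-{(4E)-6-[2-methoxy-3-methyl-5-(triisopropylsilyloxy)phenyl]-4-methyl-2-(triethylsilyloxy)hex-4-enyl}-1,2-dimethylcyclopentyl]methanol F10.
  - Dess–Martin oxidation gives the corresponding cyclopentane-1-carbaldehyde F11.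
  - Dimethylsulfonium methylide converts F11 into the terminal epoxide F12.
  - (2-Methylprop-1-enyl)magnesium bromide with catalytic CuI opens F12 at its CH2 terminus to the prenyl carbinol triethylsilyl ether F13.
  - Pyridinium p-toluenesulfonate in methanol removes the triethylsilyl group and comes back to the route at 34.

**Step 5.**
- Risk: intermolecular acylation (diolide and oligomers) outrunning closure of the strained nine-membered ring, made worse by the hindered secondary alcohol and α-branched acid.
- Fallback: close the ring at the alkene instead of the ester.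
  - It sets out from 5. Its borane 6 is coupled with 2-bromopropene (conditions of step 3) to give ethyl 2,6-dimethylhept-6-enoate F14.
  - Saponification gives 2,6-dimethylhept-6-enoic acid F15.
  - Carbodiimide esterification with commercial (R)-but-3-en-2-ol gives (2R)-but-3-en-2-yl 2,6-dimethylhept-6-enoate F16.
  - Ring-closing metathesis with (H2IMes)(PCy3)Cl2Ru=CHPh (second-generation Grubbs catalyst) in dilute hot toluene, where the ring size enforces the Z alkene, comes back to the route at 10.

## Further compounds

F1 | step 6 | ethyl (6Z,8R)-8-hydroxy-6-methylnon-6-enoate | CCOC(=O)CCCC/C(C)=C\[C@@H](C)O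
F2 | step 6 | (6Z,8R)-8-hydroxy-6-methylnon-6-enoic acid | OC(=O)CCCC/C(C)=C\[C@@H](C)O
F3 | step 6 | (7Z,9R)-7,9-dimethyl-4,5,6,9-tetrahydro-3H-oxonin-2-one | C[C@@H]1/C=C(C)\CCCCC(=O)O1
F4 | step 6 | (1R,2R)-2-methyl-2-[(E)-prop-1-enyl]cyclopentane-1-carboxylic acid | C/C=C/[C@@]1(C)CCC[C@H]1C(O)=O
F5 | step 6 | tert-butyl (1R,2R)-2-methyl-2-[(E)-prop-1-enyl]cyclopentane-1-carboxylate | C/C=C/[C@@]1(C)CCC[C@H]1C(=O)OC(C)(C)C
F6 | step 15 | tert-butyl (1R,2R)-1,2-dimethyl-2-[2-(trimethylsilyloxy)prop-2-enyl]cyclopentane-1-carboxylate | C=C(O[Si](C)(C)C)C[C@@]1(C)CCC[C@@]1(C)C(=O)OC(C)(C)C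
F7 | step 15 | tert-butyl (1R,2R)-2-(3-bromo-2-oxopropyl)-1,2-dimethylcyclopentane-1-carboxylate | BrCC(=O)C[C@@]1(C)CCC[C@@]1(C)C(=O)OC(C)(C)C
F8 | step 19 | tert-butyl (1R,2R)-2-{(4E)-2-hydroxy-6-[2-methoxy-3-methyl-5-(triisopropylsilyloxy)phenyl]-4-methylhex-4-enyl}-1,2-dimethylcyclopentane-1-carboxylate | COc1c(C)cc(O[Si](C(C)C)(C(C)C)C(C)C)cc1C/C=C(\C)CC(O)C[C@@]1(C)CCC[C@@]1(C)C(=O)OC(C)(C)C
F9 | step 19 | tert-butyl (1R,2R)-2-{(4E)-6-[2-methoxy-3-methyl-5-(triisopropylsilyloxy)phenyl]-4-methyl-2-(triethylsilyloxy)hex-4-enyl}-1,2-dimethylcyclopentane-1-carboxylate | COc1c(C)cc(O[Si](C(C)C)(C(C)C)C(C)C)cc1C/C=C(\C)CC(O[Si](CC)(CC)CC)C[C@@]1(C)CCC[C@@]1(C)C(=O)OC(C)(C)C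
F10 | step 19 | [(1R,2R)-2-{(4E)-6-[2-methoxy-3-methyl-5-(triisopropylsilyloxy)phenyl]-4-methyl-2-(triethylsilyloxy)hex-4-enyl}-1,2-dimethylcyclopentyl]methanol | COc1c(C)cc(O[Si](C(C)C)(C(C)C)C(C)C)cc1C/C=C(\C)CC(O[Si](CC)(CC)CC)C[C@@]1(C)CCC[C@@]1(C)CO
F11 | step 19 | (1R,2R)-2-{(4E)-6-[2-methoxy-3-methyl-5-(triisopropylsilyloxy)phenyl]-4-methyl-2-(triethylsilyloxy)hex-4-enyl}-1,2-dimethylcyclopentane-1-carbaldehyde | COc1c(C)cc(O[Si](C(C)C)(C(C)C)C(C)C)cc1C/C=C(\C)CC(O[Si](CC)(CC)CC)C[C@@]1(C)CCC[C@@]1(C)C=O
F12 | step 19 | 2-[(1R,2R)-2-{(4E)-6-[2-methoxy-3-methyl-5-(triisopropylsilyloxy)phenyl]-4-methyl-2-(triethylsilyloxy)hex-4-enyl}-1,2-dimethylcyclopentyl]oxirane | COc1c(C)cc(O[Si](C(C)C)(C(C)C)C(C)C)cc1C/C=C(\C)CC(O[Si](CC)(CC)CC)C[C@@]1(C)CCC[C@@]1(C)C1CO1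
F13 | step 19 | 1-[(1R,2R)-2-{(4E)-6-[2-methoxy-3-methyl-5-(triisopropylsilyloxy)phenyl]-4-methyl-2-(triethylsilyloxy)hex-4-enyl}-1,2-dimethylcyclopentyl]-4-methylpent-3-en-1-ol | COc1c(C)cc(O[Si](C(C)C)(C(C)C)C(C)C)cc1C/C=C(\C)CC(O[Si](CC)(CC)CC)C[C@@]1(C)CCC[C@@]1(C)C(O)CC=C(C)C
F14 | step 5 | ethyl 2,6-dimethylhept-6-enoate | CCOC(=O)C(C)CCCC(C)=C
F15 | step 5 | 2,6-dimethylhept-6-enoic acid | OC(=O)C(C)CCCC(C)=C
F16 | step 5 | (2R)-but-3-en-2-yl 2,6-dimethylhept-6-enoate | C[C@@H](OC(=O)C(C)CCCC(C)=C)C=C
A1 | alternative 1 | 2-tert-butyl-6-methyl-4H-1,3-dioxin-4-one (one enantiomer; the structures of A1 and A3 do not show the hand of the acetal centre) | CC1=CC(=O)OC(C(C)(C)C)O1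
A2 | alternative 1 | 1,2-dimethylcyclopentene | CC1=C(C)CCC1
A3 | alternative 1 | cis-anti-cis photoadduct (2-tert-butyl-1,3-dioxan-4-one fused to 1,5-dimethylbicyclo[3.2.0]heptane) | C[C@@]12OC(C(C)(C)C)OC(=O)[C@@H]1[C@@]3(C)CCC[C@@]23C
A4 | alternative 2 | meso cis-3a,6a-dimethylhexahydropentalen-2(1H)-one | O=C1C[C@@]2(C)CCC[C@@]2(C)C1
A5 | alternative 2 | (4aR,7aR)-4a,7a-dimethylhexahydrocyclopenta[c]pyran-3(1H)-one | O=C1C[C@@]2(C)CCC[C@@]2(C)CO1
A6 | alternative 3 | (6aR)-6a-methyl-4,5,6,6a-tetrahydropentalen-2(1H)-one | O=C1C[C@@]2(C)CCCC2=C1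
A7 | alternative 3 | cis-3a,6a-dimethyl-1-(3-methylbut-2-enyl)hexahydropentalen-2(1H)-one | O=C1C[C@@]2(C)CCC[C@@]2(C)[C@H]1CC=C(C)C
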